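The eleven-membered carbocycle is closed at the central sp2–sp2 bond of its 2-substituted 1,3-diene: between the ring carbon that bears the exocyclic methylene and the neighbouring ring CH=, whose alkene partner is attached to the quaternary C(CH3)2. A macrocyclic 11-endo Mizoroki–Heck reaction of an acyclic 2-iodo-1-alkene onto a terminal vinyl group achieves this in one operation: the iodoalkene becomes the exocyclic methylene unit and, because the C(CH3)2 carbon carries no hydrogen, β-hydride elimination can only deliver the conjugated (E)-ring alkene. The precursor is a linear iodotriene vanillate (phenol as acetate) whose carbinol centre comes from Brown reverse prenylation and whose (E)-trisubstituted alkene comes from a Johnson–Claisen rearrangement.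

Key step: step 8

Assumption: the single stereocentre of the target is (R) (O > C(CH3)2 > ring CH2 > H); the phenol is carried as its acetate until the last step, and 4-acetoxy-3-methoxybenzoic acid is taken as a purchasable starting material.

Step 1
Reactants: 1 pent-4-yn-1-ol
Product: 2 4-iodopent-4-en-1-ol
Conditions: NaI, Me3SiCl, H2O, MeCN, 0 °C to rt
Reagents that add atoms: sodium iodide, [Na+].[I-]
Why: HI generated in the flask should add once across the terminal alkyne in the Markovnikov sense (hydroiodination) to give the 2-iodo-1-alkene, any silyl ether at oxygen being hydrolysed on aqueous work-up.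

Step 2
Reactants: 2 4-iodopent-4-en-1-ol
Product: 3 4-iodopent-4-enal
Conditions: Dess–Martin periodinane, CH2Cl2, 0 °C to rt
Reagents that add atoms: none
Why: Dess–Martin oxidation should convert the primary alcohol into the aldehyde under near-neutral conditions that leave the alkenyl iodide untouched.

Step 3
Reactants: 3 4-iodopent-4-enal
Product: 4 (±)-6-iodo-2-methylhepta-1,6-dien-3-ol
Conditions: isopropenylmagnesium bromide, THF, −78 °C; then H2O/aq. NH4Cl
Reagents that add atoms: isopropenylmagnesium bromide, C=C(C)[Mg]Br
Why: Grignard 1,2-addition to the aldehyde at low temperature is far faster than iodine–magnesium exchange at the alkenyl iodide; the carbinol centre is formed racemic, which is irrelevant because it is destroyed in step 4.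

Step 4
Reactants: 4 (±)-6-iodo-2-methylhepta-1,6-dien-3-ol
Product: 6 ethyl (4E)-8-iodo-4-methylnona-4,8-dienoate, via ketene acetal 5 (not isolated)
Conditions: MeC(OEt)3 (excess), EtCO2H (cat.), 140 °C, EtOH distilled off
Reagents that add atoms: triethyl orthoacetate, CCOC(C)(OCC)OCC
Why: Johnson–Claisen rearrangement, in which the [3,3]-shift of the ketene acetal through a chair transition state with the iodoalkenyl side chain equatorial (avoiding a 1,3-diaxial clash with OEt) should give the (E)-trisubstituted alkene.

Step 5
Reactants: 6 ethyl (4E)-8-iodo-4-methylnona-4,8-dienoate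
Product: 7 (4E)-8-iodo-4-methylnona-4,8-dienal
Conditions: i-Bu2AlH (1.05 equiv), CH2Cl2, −78 °C; MeOH, then aq. potassium sodium tartrate (KNaC4H4O6)
Reagents that add atoms: none
Why: partial reduction of the ester should stop at the aldehyde because the tetrahedral aluminium hemiacetal is stable at −78 °C and collapses only on work-up; alkenes and the alkenyl iodide are inert.

Step 6
Reactants: 7 (4E)-8-iodo-4-methylnona-4,8-dienal
Product: 9 (4R,7E)-11-iodo-3,3,7-trimethyldodeca-1,7,11-trien-4-ol, via borinate ester 8 (not isolated)
Conditions: (−)-Ipc2BOMe [from (+)-α-pinene], prenylmagnesium chloride, THF/Et2O, −78 to 0 °C; then 7, −78 °C; then aq. NaOH, H2O2, 0 °C to rt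
Reagents that add atoms: prenylmagnesium chloride (3-methylbut-2-enylmagnesium chloride), CC(C)=CC[Mg]Cl
Why: Brown asymmetric reverse prenylation, in which the prenylborane adds through its γ-carbon in a closed chair Zimmerman–Traxler transition state and the (+)-α-pinene-derived isopinocampheyl groups direct attack to the Si face of the aldehyde, which should set the (R)-carbinol next to the new quaternary carbon.

Step 7
Reactants: 9 (4R,7E)-11-iodo-3,3,7-trimethyldodeca-1,7,11-trien-4-ol; 10 4-acetoxy-3-methoxybenzoic acid
Product: 12 (4R,7E)-11-iodo-3,3,7-trimethyldodeca-1,7,11-trien-4-yl 4-acetoxy-3-methoxybenzoate, via acid chloride 11 (not isolated)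
Conditions: 10, (COCl)2, DMF (cat.), CH2Cl2, rt, evaporate; then 9, Et3N, DMAP, CH2Cl2, 0 to 40 °C
Reagents that add atoms: none
Why: DMAP-catalysed acylation of the hindered secondary alcohol by the aroyl chloride (nucleophilic catalysis through the acylpyridinium ion) forms the O–acyl bond without touching the C–O bond, so the (R) configuration is retained.

Step 8
Reactants: 12 (4R,7E)-11-iodo-3,3,7-trimethyldodeca-1,7,11-trien-4-yl 4-acetoxy-3-methoxybenzoate
Product: 13 (1R,3E,8E)-2,2,9-trimethyl-5-methylidenecycloundeca-3,8-dien-1-yl 4-acetoxy-3-methoxybenzoate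
Conditions: Pd(OAc)2 (0.2 equiv), PPh3 (0.4 equiv), Ag2CO3 (1.5 equiv), MeCN, 70 °C, syringe-pump addition of 12 to about 1 mM
Reagents that add atoms: none
Why: Zerovalent palladium formed in the flask inserts into the C(sp2)–I bond of the 2-iodo-1-alkene, Ag2CO3 removes iodide to give a cationic alkenyl complex of divalent palladium, and syn-carbopalladation of the only monosubstituted alkene followed by syn-β-hydride elimination creates the central single bond of the diene (intramolecular Mizoroki–Heck reaction). The closest known reaction types are macrocyclic Heck closures of iodoalkenes onto terminal alkenes and palladium-catalysed closures of the humulene ring by intramolecular coupling. The eleven-membered ring closes in the 11-endo-trig mode, the alkenyl carbon bonding to the terminal CH2 because the internal alkene carbon is neopentylic, while 4-exo or 5-endo attack on the nearby trisubstituted alkene is geometrically disfavoured. No stereocentre is formed and the carbinol centre, insulated by the quaternary carbon, is untouched; the new ring alkene should be E because the alkylpalladium intermediate eliminates through the conformer with the ring chain and C(CH3)2 anti, and silver-mediated removal of the palladium hydride prevents re-addition. The step needs one direction of elimination and ring closure over oligomerisation: the first is secured because the carbon next to palladium on the far side is the hydrogen-free C(CH3)2, the second is sought by slow addition at high dilution, aided by the gem-dimethyl group and the two rigid alkene units of the chain.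

Step 9
Reactants: 13 (1R,3E,8E)-2,2,9-trimethyl-5-methylidenecycloundeca-3,8-dien-1-yl 4-acetoxy-3-methoxybenzoate
Product: 14 (1R,3E,8E)-2,2,9-trimethyl-5-methylidenecycloundeca-3,8-dien-1-yl 4-hydroxy-3-methoxybenzoate
Conditions: pyrrolidine (3 equiv), CH2Cl2, 0 °C to rt
Reagents that add atoms: none
Why: aminolysis of the activated aryl acetate is much faster than attack on the hindered secondary alkyl benzoate, so chemoselective deacetylation should free the phenol and give the target.

Compound list
1 | pent-4-yn-1-ol | C#CCCCO | starting material
2 | 4-iodopent-4-en-1-ol | C=C(I)CCCO | intermediate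
3 | 4-iodopent-4-enal | C=C(I)CCC=O | intermediate
4 | (±)-6-iodo-2-methylhepta-1,6-dien-3-ol | C=C(C)C(O)CCC(I)=C | intermediate
5 | 3-[(1-ethoxyethenyl)oxy]-6-iodo-2-methylhepta-1,6-diene (ketene acetal) | C=C(OCC)OC(CCC(I)=C)C(C)=C | intermediate
6 | ethyl (4E)-8-iodo-4-methylnona-4,8-dienoate | CCOC(=O)CC/C(C)=C/CCC(I)=C | intermediate
7 | (4E)-8-iodo-4-methylnona-4,8-dienal | O=CCC/C(C)=C/CCC(I)=C | intermediate
8 | (4R,7E)-11-iodo-3,3,7-trimethyldodeca-1,7,11-trien-4-yl diisopinocampheylborinate | C=CC(C)(C)[C@H](OB([C@@H]1C[C@@H]2C[C@H]([C@H]1C)C2(C)C)[C@@H]1C[C@@H]2C[C@H]([C@H]1C)C2(C)C)CC/C(C)=C/CCC(I)=C | intermediate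
9 | (4R,7E)-11-iodo-3,3,7-trimethyldodeca-1,7,11-trien-4-ol | C=CC(C)(C)[C@H](O)CC/C(C)=C/CCC(I)=C | intermediate
10 | 4-acetoxy-3-methoxybenzoic acid | CC(=O)Oc1ccc(C(=O)O)cc1OC | starting material
11 | 4-acetoxy-3-methoxybenzoyl chloride | CC(=O)Oc1ccc(C(=O)Cl)cc1OC | intermediate
12 | (4R,7E)-11-iodo-3,3,7-trimethyldodeca-1,7,11-trien-4-yl 4-acetoxy-3-methoxybenzoate | C=CC(C)(C)[C@H](OC(=O)c1ccc(OC(C)=O)c(OC)c1)CC/C(C)=C/CCC(I)=C | intermediate
13 | (1R,3E,8E)-2,2,9-trimethyl-5-methylidenecycloundeca-3,8-dien-1-yl 4-acetoxy-3-methoxybenzoate | C=C1/C=C/C(C)(C)[C@H](OC(=O)c2ccc(OC(C)=O)c(OC)c2)CC/C(C)=C/CC1 | intermediate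
14 | (1R,3E,8E)-2,2,9-trimethyl-5-methylidenecycloundeca-3,8-dien-1-yl 4-hydroxy-3-methoxybenzoate | C=C1/C=C/C(C)(C)[C@H](OC(=O)c2ccc(O)c(OC)c2)CC/C(C)=C/CC1 | target

Total step count: 9. Longest linear sequence: 9 steps (1 to 14).

Steps most likely to fail

Step 8. Intermolecular Heck coupling (oligomerisation) may outpace closure of the strained eleven-membered ring, or the alkenylpalladium intermediate may decompose before it finds the hindered vinyl group. The fallback sets out from 12: cross-metathesis of its terminal vinyl group with vinylboronic acid pinacol ester (second-generation Hoveyda–Grubbs catalyst, CH2Cl2, 40 °C; the iodoalkene and the trisubstituted alkene are poor metathesis partners) should give the (E)-alkenylboronate F1. Intramolecular Suzuki–Miyaura coupling of F1 (Pd(PPh3)4, Ag2O, THF, high dilution) would then form the same diene bond with retention of both alkene geometries and come back to the route at 13.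

Step 6. Facial selectivity of the allylboration may be poor, for example if magnesium salts open non-chair pathways or the prenylborane forms incompletely. The fallback sets out from 7: γ-selective addition of prenylmagnesium chloride (THF, −78 °C) should give the racemic alcohol F2, and Dess–Martin oxidation the α-quaternary ketone F3. Corey–Bakshi–Shibata reduction of F3 ((S)-2-methyl-CBS-oxazaborolidine (cat.), catecholborane, toluene, −78 °C), with the tert-alkyl group acting as the large substituent, should give the (R)-alcohol and come back to the route at 9.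

Step 5. Over-reduction may occur if the aluminium hemiacetal collapses before the quench, so that the aldehyde is reduced further. The fallback sets out from 6: exhaustive reduction with excess i-Bu2AlH (CH2Cl2, −78 to 0 °C) should give the primary alcohol F4, and Dess–Martin oxidation of F4 (CH2Cl2, rt) comes back to the route at 7.

Further compounds
F1 | step 8 | (4R,1E? no: (1E,7E)-chain) (4R,7E)-11-iodo-3,3,7-trimethyl-1-(4,4,5,5-tetramethyl-1,3,2-dioxaborolan-2-yl)dodeca-1(E),7,11-trien-4-yl 4-acetoxy-3-methoxybenzoate | CC1(C)OB(/C=C/C(C)(C)[C@H](OC(=O)c2ccc(OC(C)=O)c(OC)c2)CC/C(C)=C/CCC(I)=C)OC1(C)C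
F2 | step 6 | (±)-(7E)-11-iodo-3,3,7-trimethyldodeca-1,7,11-trien-4-ol | C=CC(C)(C)C(O)CC/C(C)=C/CCC(I)=C
F3 | step 6 | (7E)-11-iodo-3,3,7-trimethyldodeca-1,7,11-trien-4-one | C=CC(C)(C)C(=O)CC/C(C)=C/CCC(I)=C
F4 | step 5 | (4E)-8-iodo-4-methylnona-4,8-dien-1-ol | OCCC/C(C)=C/CCC(I)=C
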